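## Retrosynthetic overview

1. Target ⇒ monoprenyl spiro-trione + prenyl methyl carbonate; a zerovalent-palladium allylation puts the second prenyl group on ring A.
2. Ring A (trione) ⇒ bridged lactone ester of the hydrindane + 1,3-dianion of a prenylated β-diketone (Claisen, then Dieckmann-type closure). The lactone carbonyl is tied cis to the C4 oxygen, and this fixes the spiro carbon.
3. Lactone bridge ⇒ exo-methylene geminal diester, by cobalt-hydride hydrolactonisation (sets the C4 tertiary carbinol).
4. Ring B (cyclohexane, quaternary C6) ⇒ palladium-catalysed intramolecular allylic C–H alkylation of an isopropenyl group by a tethered malonate (key bond).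
5. Ring C (cyclopentane) ⇒ cyclopent-2-en-1-one, by rhodium-catalysed asymmetric conjugate addition/aldol, malonate Michael addition and MeMgBr addition. Rings close in the order C, B, lactone bridge, A.

Assumption: β-triketone units are written in one enol form (21 and F7 as dienols); monomeric formaldehyde (cracked paraformaldehyde) and isopropenylmagnesium bromide solution are taken as commercial.

## Route

Step 1
Reactants: 1 cyclopent-2-en-1-one; 2 isopropenylmagnesium bromide; 3 formaldehyde
Product: 6 (2S,3S)-2-(hydroxymethyl)-3-(prop-1-en-2-yl)cyclopentan-1-one, via isopropenylzirconocene chloride 4 (not isolated), via zirconium enolate 5 (not isolated)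
Conditions: Cp2ZrCl2 (1.1 equiv), THF, 0 °C; then 1, [Rh(cod)(MeCN)2]BF4 (5 mol%), (S)-BINAP (6 mol%), rt; then 3 (monomer in THF), −78 to −20 °C; aq. NH4Cl
Reagents that add atoms: none
Why: Rhodium/(S)-BINAP-catalysed asymmetric 1,4-addition of the alkenylzirconocene (Hayashi-type conjugate addition) sets C3 as S, and the zirconium enolate then adds to formaldehyde (aldol) anti to the new C3 substituent, giving the 2,3-trans ketol.

Step 2
Reactants: 7 malonic acid
Product: 8 dimethyl malonate
Conditions: MeOH, H2SO4 (cat.), reflux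
Reagents that add atoms: methanol, CO
Why: Fischer esterification of the diacid in excess methanol.

Step 3
Reactants: 6 (2S,3S)-2-(hydroxymethyl)-3-(prop-1-en-2-yl)cyclopentan-1-one; 8 dimethyl malonate
Product: 11 dimethyl 2-{[(1R,5S)-2-oxo-5-(prop-1-en-2-yl)cyclopentyl]methyl}propanedioate, via mesylate 9 (not isolated), via exo-methylene ketone 10 (not isolated)
Conditions: MsCl, Et3N, CH2Cl2, 0 °C; then 8, DBU (20 mol%), 0 °C to rt
Reagents that add atoms: none
Why: Mesylation and E1cB loss of methanesulfonate give the exo-methylene ketone, which is trapped at once by Michael addition of the malonate, and the enolisable C1 centre of the side-arm carbon settles trans to the isopropenyl group (thermodynamic control).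

Step 4
Reactants: 11 dimethyl 2-{[(1R,5S)-2-oxo-5-(prop-1-en-2-yl)cyclopentyl]methyl}propanedioate
Product: 12 dimethyl 2-{[(1R,2S,5S)-2-hydroxy-2-methyl-5-(prop-1-en-2-yl)cyclopentyl]methyl}propanedioate
Conditions: MeMgBr (3 equiv), THF, −78 to −40 °C; aq. NH4Cl at −78 °C
Reagents that add atoms: methylmagnesium bromide, C[Mg]Br
Why: Grignard 1,2-addition in which the first equivalent forms the magnesium malonate and the next adds methyl to the ketone face anti to the bulky adjacent side arm (expected about 6:1), so the new tertiary hydroxyl is cis to that arm (2S); the minor epimer is removed by chromatography and the cold quench avoids δ-lactonisation.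

Step 5
Reactants: 12 dimethyl 2-{[(1R,2S,5S)-2-hydroxy-2-methyl-5-(prop-1-en-2-yl)cyclopentyl]methyl}propanedioate
Product: 13 dimethyl (1S,3aS,7aR)-1-hydroxy-1-methyl-4-methylideneoctahydro-6H-indene-6,6-dicarboxylate
Conditions: Pd(OAc)2 (10 mol%), 1,2-bis(phenylsulfinyl)ethane (10 mol%), 2,6-dimethyl-1,4-benzoquinone (1.5 equiv), AcOH (0.5 equiv), 1,4-dioxane/DMSO 4:1, 45 °C
Reagents that add atoms: none
Why: Proposed new method: divalent palladium ligated by the bis-sulfoxide cleaves an allylic C–H bond of the isopropenyl methyl group (the ring methine C–H is too hindered) to give a 2-substituted π-allyl palladium whose two CH2 termini are equivalent, the tethered malonate closes ring B through a chair transition state with both ring-fusion bonds equatorial (trans-hydrindane, quaternary C6), and the quinone returns zerovalent palladium to the divalent state; the closest known reactions are the palladium/sulfoxide-catalysed intermolecular allylic C–H alkylation of monosubstituted terminal olefins and the Tsuji–Trost cyclisation of malonates onto 2-substituted allyl carbonates, whereas a 1,1-disubstituted olefin with a malonate closing a ring onto a quaternary carbon has not been shown.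

Step 6
Reactants: 13 dimethyl (1S,3aS,7aR)-1-hydroxy-1-methyl-4-methylideneoctahydro-6H-indene-6,6-dicarboxylate
Product: 14 methyl (1S,3aS,4R,6R,7aR)-1-hydroxy-1,4-dimethyl-8-oxooctahydro-1H-4,6-(epoxymethano)indene-6-carboxylate
Conditions: [N,N'-bis(3,5-di-tert-butylsalicylidene)-1,2-cyclohexanediaminato]cobalt, C36H52CoN2O2 (5 mol%), N-fluoro-2,4,6-trimethylpyridinium tetrafluoroborate (1.5 equiv), PhSiH3 (1.2 equiv), PhCF3, rt
Reagents that add atoms: none
Why: Cobalt-hydride hydrogen-atom transfer with radical–polar crossover (hydroacyloxylation of an alkenyl ester): only the axial ester on C6 can reach the tertiary C4 cation equivalent, so the C4–O bond forms axially (4R, methyl equatorial), that ester loses its methyl to collidine, and the two ester groups are told apart.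

Step 7
Reactants: 15 3-methylbutan-2-one; 16 ethyl acetate
Product: 17 5-methylhexane-2,4-dione
Conditions: NaH (2 equiv), THF, reflux; then 1 M HCl
Reagents that add atoms: none
Why: Crossed Claisen condensation, in which acylation at the methyl group is the only one made irreversible by deprotonation of the β-diketone formed.

Step 8
Reactants: 17 5-methylhexane-2,4-dione; 18 1-bromo-3-methylbut-2-ene
Product: 19 2,9-dimethyldec-8-ene-3,5-dione
Conditions: LiN(iPr)2 (2.1 equiv), THF, −78 to 0 °C; then 18, 0 °C; 1 M HCl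
Reagents that add atoms: none
Why: Alkylation of the β-diketone 1,3-dianion at its terminal methyl-derived carbon, the most basic site (Hauser–Harris γ-alkylation).

Step 9
Reactants: 14 methyl (1S,3aS,4R,6R,7aR)-1-hydroxy-1,4-dimethyl-8-oxooctahydro-1H-4,6-(epoxymethano)indene-6-carboxylate; 19 2,9-dimethyldec-8-ene-3,5-dione
Product: 21 (1'S,3a'S,4'R,6'S,7a'R)-1',2,4,4'-tetrahydroxy-1',4'-dimethyl-3-(3-methylbut-2-en-1-yl)-5-(2-methylpropanoyl)-1',2',3',3a',4',5',7',7a'-octahydrospiro[cyclohexa-2,4-diene-1,6'-inden]-6-one, via open-chain triketo ester 20 (not isolated)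
Conditions: 19 (2.5 equiv), LiN(iPr)2 (5.1 equiv), THF, −78 to 0 °C; then 14, −78 °C to rt, then 45 °C; 1 M HCl
Reagents that add atoms: none
Why: Harris-type acylation of the dianion at its CH2 terminus by the strained lactone carbonyl (more reactive than the hindered equatorial methyl ester), then Claisen (Dieckmann-type) closure of the central carbon onto that ester, builds ring A; the lactone carbonyl, already cis to the C4 oxygen, becomes the ring carbon next to the prenylated carbon, which fixes the spiro carbon as S.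

Step 10
Reactants: 22 3-methylbut-2-en-1-ol
Product: 23 methyl 3-methylbut-2-en-1-yl carbonate
Conditions: ClCO2Me, pyridine, CH2Cl2, 0 °C
Reagents that add atoms: methyl chloroformate, COC(=O)Cl
Why: Acylation of the primary allylic alcohol by the chloroformate.

Step 11
Reactants: 21 monoprenyl spiro-trione (name as in step 9); 23 methyl 3-methylbut-2-en-1-yl carbonate
Product: 24 (1'S,3a'S,4'R,6'S,7a'R)-1',4,4'-trihydroxy-1',4'-dimethyl-3,3-bis(3-methylbut-2-en-1-yl)-5-(2-methylpropanoyl)-1',2',3',3a',4',5',7',7a'-octahydrospiro[cyclohex-4-ene-1,6'-indene]-2,6-dione (CNP0273836.6)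
Conditions: Pd(PPh3)4 (5 mol%), THF, rt
Reagents that add atoms: none
Why: Tsuji–Trost decarboxylative allylation in which the released methoxide deprotonates the dienol and the ring carbon that already carries one prenyl group (not the acyl-bearing carbon) attacks the unsubstituted terminus of the 1,1-dimethylallyl palladium, giving the geminal diprenyl centre.

## Compound list

1 | cyclopent-2-en-1-one | O=C1CCC=C1 | starting material
2 | isopropenylmagnesium bromide (prop-1-en-2-ylmagnesium bromide) | CC(=C)[Mg]Br | starting material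
3 | formaldehyde | C=O | starting material
4 | chloridobis(cyclopentadienyl)(prop-1-en-2-yl)zirconium | CC(=C)[Zr](Cl)(C1C=CC=C1)C1C=CC=C1 | intermediate (not isolated)
5 | chloridobis(cyclopentadienyl)zirconium (3S)-3-(prop-1-en-2-yl)cyclopent-1-en-1-olate | CC(=C)[C@H]1CCC(O[Zr](Cl)(C2C=CC=C2)C2C=CC=C2)=C1 | intermediate (not isolated)
6 | (2S,3S)-2-(hydroxymethyl)-3-(prop-1-en-2-yl)cyclopentan-1-one | OC[C@@H]1[C@H](CCC1=O)C(C)=C | intermediate
7 | malonic acid | OC(=O)CC(=O)O | starting material
8 | dimethyl malonate | COC(=O)CC(=O)OC | intermediate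
9 | [(1S,5S)-2-oxo-5-(prop-1-en-2-yl)cyclopentyl]methyl methanesulfonate | CS(=O)(=O)OC[C@@H]1[C@H](CCC1=O)C(C)=C | intermediate (not isolated)
10 | (3R)-2-methylidene-3-(prop-1-en-2-yl)cyclopentan-1-one | C=C1[C@H](CCC1=O)C(C)=C | intermediate (not isolated)
11 | dimethyl 2-{[(1R,5S)-2-oxo-5-(prop-1-en-2-yl)cyclopentyl]methyl}propanedioate | COC(=O)C(C[C@@H]1[C@H](CCC1=O)C(C)=C)C(=O)OC | intermediate
12 | dimethyl 2-{[(1R,2S,5S)-2-hydroxy-2-methyl-5-(prop-1-en-2-yl)cyclopentyl]methyl}propanedioate | COC(=O)C(C[C@@H]1[C@H](CC[C@]1(C)O)C(C)=C)C(=O)OC | intermediate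
13 | dimethyl (1S,3aS,7aR)-1-hydroxy-1-methyl-4-methylideneoctahydro-6H-indene-6,6-dicarboxylate (trans-fused) | COC(=O)C1(C[C@@H]2[C@H](CC[C@]2(C)O)C(=C)C1)C(=O)OC | intermediate
14 | methyl (1S,3aS,4R,6R,7aR)-1-hydroxy-1,4-dimethyl-8-oxooctahydro-1H-4,6-(epoxymethano)indene-6-carboxylate (γ-lactone between the C6 carboxyl and the C4 oxygen) | COC(=O)[C@@]12C[C@@H]3[C@H](CC[C@]3(C)O)[C@@](C)(C1)OC2=O | intermediate
15 | 3-methylbutan-2-one | CC(C)C(C)=O | starting material
16 | ethyl acetate | CCOC(C)=O | starting material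
17 | 5-methylhexane-2,4-dione | CC(C)C(=O)CC(C)=O | intermediate
18 | 1-bromo-3-methylbut-2-ene (prenyl bromide) | CC(C)=CCBr | starting material
19 | 2,9-dimethyldec-8-ene-3,5-dione | CC(C)C(=O)CC(=O)CCC=C(C)C | intermediate
20 | methyl (1S,3aS,4R,6S,7aR)-1,4-dihydroxy-1,4-dimethyl-6-[6-methyl-2-(3-methylbut-2-en-1-yl)-3,5-dioxoheptanoyl]octahydro-1H-indene-6-carboxylate | COC(=O)[C@]1(C[C@@H]2[C@H](CC[C@]2(C)O)[C@](C)(O)C1)C(=O)C(CC=C(C)C)C(=O)CC(=O)C(C)C | intermediate (not isolated)
21 | (1'S,3a'S,4'R,6'S,7a'R)-1',2,4,4'-tetrahydroxy-1',4'-dimethyl-3-(3-methylbut-2-en-1-yl)-5-(2-methylpropanoyl)-1',2',3',3a',4',5',7',7a'-octahydrospiro[cyclohexa-2,4-diene-1,6'-inden]-6-one (C6' is the spiro carbon) | CC(C)=CCC1=C(O)[C@@]2(C[C@@H]3[C@H](CC[C@]3(C)O)[C@](C)(O)C2)C(=O)C(C(=O)C(C)C)=C1O | intermediate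
22 | 3-methylbut-2-en-1-ol | CC(C)=CCO | starting material
23 | methyl 3-methylbut-2-en-1-yl carbonate | COC(=O)OCC=C(C)C | intermediate
24 | (1'S,3a'S,4'R,6'S,7a'R)-1',4,4'-trihydroxy-1',4'-dimethyl-3,3-bis(3-methylbut-2-en-1-yl)-5-(2-methylpropanoyl)-1',2',3',3a',4',5',7',7a'-octahydrospiro[cyclohex-4-ene-1,6'-indene]-2,6-dione | CC(C)=CCC1(CC=C(C)C)C(=O)[C@@]2(C[C@@H]3[C@H](CC[C@]3(C)O)[C@](C)(O)C2)C(=O)C(C(=O)C(C)C)=C1O | target

## Step count and risks

Total step count: 11.

Longest linear sequence: 7 steps (1, 3, 4, 5, 6, 9, 11 from cyclopent-2-en-1-one; the chain from malonic acid through step 2 is also 7).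

The three steps most likely to fail:

**Step 5 (the proposed new C–H alkylation).** Wacker-type attack at the internal olefin carbon or low turnover with the weakly acidic malonate could compete. The fallback uses known chemistry and sets out from 12. Allylic hydroxylation of the isopropenyl methyl group (SeO2 cat., t-BuOOH, CH2Cl2) gives dimethyl 2-{[(1R,2S,5S)-2-hydroxy-5-(3-hydroxyprop-1-en-2-yl)-2-methylcyclopentyl]methyl}propanedioate F1. ClCO2Me and pyridine convert its primary hydroxyl into dimethyl 2-{[(1R,2S,5S)-2-hydroxy-5-{3-[(methoxycarbonyl)oxy]prop-1-en-2-yl}-2-methylcyclopentyl]methyl}propanedioate F2. Pd(PPh3)4 (zerovalent palladium) in THF at 60 °C then closes ring B by Tsuji–Trost cyclisation, and the sequence comes back to the route at 13.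

**Step 6 (hydrolactonisation).** The hindered tertiary radical could be reduced or eliminated instead of being captured by the ester. The fallback sets out from 13. Saponification (LiOH, THF/MeOH/H2O, 60 °C) gives (1S,3aS,7aR)-1-hydroxy-1-methyl-4-methylideneoctahydro-6H-indene-6,6-dicarboxylic acid F3. Iodolactonisation (I2, NaHCO3, MeCN/H2O), in which only the axial carboxylate can reach C4, gives (1S,3aS,4R,6R,7aR)-1-hydroxy-4-(iodomethyl)-1-methyl-8-oxooctahydro-1H-4,6-(epoxymethano)indene-6-carboxylic acid F4. MeI and K2CO3 give methyl (1S,3aS,4R,6R,7aR)-1-hydroxy-4-(iodomethyl)-1-methyl-8-oxooctahydro-1H-4,6-(epoxymethano)indene-6-carboxylate F5. Hydrogenolysis of the C–I bond (H2, Pd/C, Et3N, EtOAc) comes back to the route at 14.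

**Step 9 (ring A annulation).** The secondary dianion carbon may add sluggishly to the lactone carbonyl on a quaternary carbon, or may attack the ester instead, which would invert the spiro centre. The fallback sets out from 14 and uses the dianion of the unprenylated diketone 17 (LiN(iPr)2, THF), whose primary carbanion is smaller and more reactive. It adds to the lactone to give methyl (1S,3aS,4R,6S,7aR)-1,4-dihydroxy-1,4-dimethyl-6-(6-methyl-3,5-dioxoheptanoyl)octahydro-1H-indene-6-carboxylate F6 (not isolated). F6 cyclises in the same flask to (1'S,3a'S,4'R,6'S,7a'R)-1',2,4,4'-tetrahydroxy-1',4'-dimethyl-5-(2-methylpropanoyl)-1',2',3',3a',4',5',7',7a'-octahydrospiro[cyclohexa-2,4-diene-1,6'-inden]-6-one F7. Pd(PPh3)4 with one equivalent of 23 then prenylates the ring CH carbon, and the sequence comes back to the route at 21.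

## Further compounds

F1 | step 5 | dimethyl 2-{[(1R,2S,5S)-2-hydroxy-5-(3-hydroxyprop-1-en-2-yl)-2-methylcyclopentyl]methyl}propanedioate | COC(=O)C(C[C@@H]1[C@H](CC[C@]1(C)O)C(=C)CO)C(=O)OC
F2 | step 5 | dimethyl 2-{[(1R,2S,5S)-2-hydroxy-5-{3-[(methoxycarbonyl)oxy]prop-1-en-2-yl}-2-methylcyclopentyl]methyl}propanedioate | COC(=O)C(C[C@@H]1[C@H](CC[C@]1(C)O)C(=C)COC(=O)OC)C(=O)OC
F3 | step 6 | (1S,3aS,7aR)-1-hydroxy-1-methyl-4-methylideneoctahydro-6H-indene-6,6-dicarboxylic acid | OC(=O)C1(C[C@@H]2[C@H](CC[C@]2(C)O)C(=C)C1)C(=O)O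
F4 | step 6 | (1S,3aS,4R,6R,7aR)-1-hydroxy-4-(iodomethyl)-1-methyl-8-oxooctahydro-1H-4,6-(epoxymethano)indene-6-carboxylic acid | OC(=O)[C@@]12C[C@@H]3[C@H](CC[C@]3(C)O)[C@@](CI)(C1)OC2=O
F5 | step 6 | methyl (1S,3aS,4R,6R,7aR)-1-hydroxy-4-(iodomethyl)-1-methyl-8-oxooctahydro-1H-4,6-(epoxymethano)indene-6-carboxylate | COC(=O)[C@@]12C[C@@H]3[C@H](CC[C@]3(C)O)[C@@](CI)(C1)OC2=O
F6 | step 9 | methyl (1S,3aS,4R,6S,7aR)-1,4-dihydroxy-1,4-dimethyl-6-(6-methyl-3,5-dioxoheptanoyl)octahydro-1H-indene-6-carboxylate | COC(=O)[C@]1(C[C@@H]2[C@H](CC[C@]2(C)O)[C@](C)(O)C1)C(=O)CC(=O)CC(=O)C(C)C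
F7 | step 9 | (1'S,3a'S,4'R,6'S,7a'R)-1',2,4,4'-tetrahydroxy-1',4'-dimethyl-5-(2-methylpropanoyl)-1',2',3',3a',4',5',7',7a'-octahydrospiro[cyclohexa-2,4-diene-1,6'-inden]-6-one | C1=C(O)[C@@]2(C[C@@H]3[C@H](CC[C@]3(C)O)[C@](C)(O)C2)C(=O)C(C(=O)C(C)C)=C1O
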